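**Retrosynthetic overview**

1. Feature: in the 14-membered carbocycle C1–C14, the ring olefin C7=C8 with CH2OH on C8 is the product pattern of an allyl sulfoxide → sulfenate [2,3] shift. A C7 phenylsulfinyl group beside a C8 exo-methylene is therefore its precursor, and it makes C7 a carbon nucleophile.
2. Key disconnection C6–C7: the lithiated allyl sulfoxide (C7) is alkylated intramolecularly by the primary C6 iodide; this one step forms the only ring.
3. Seco precursor 23: the (Z)-C3=C4 olefin and the C6 iodide arm come from a Still–Wittig rearrangement; the C7 sulfoxide comes from the C7 allylic alcohol by a sulfenate → sulfoxide shift.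
4. C1 (R) and the (E)-C15=C16 olefin come from a Johnson–Claisen rearrangement of an (R)-C16 carbinol (Brown allylation, then cross-metathesis to the prenyl group).
5. The C9–C10 bond joins geranyl bromide to the dianion of 2-methylprop-2-en-1-ol; C16 is oxygenated with SeO2.

Key step: step 17

Assumption: locants C1–C19 are those of the target throughout (ring C1–C14 with C1 the (R) centre, side chain C15–C19); the C3 carbinol epimers (14–16) and the sulfur/C7 epimers (22–26) are carried as mixtures because these centres are erased later.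

**Route**

Step 1
Reactants: 1 geraniol
Product: 2 geranyl bromide [(2E)-1-bromo-3,7-dimethylocta-2,6-diene]
Conditions: PBr3, Et2O, −10 → 0 °C
Reagents that add atoms: phosphorus tribromide BrP(Br)Br
Why: PBr3 bromination of a primary allylic alcohol proceeds by SN2 on the phosphite ester at low temperature and should leave the olefin position and geometry unchanged.

Step 2
Reactants: 2 geranyl bromide; 3 2-methylprop-2-en-1-ol
Product: 5 (5E)-6,10-dimethyl-2-methylideneundeca-5,9-dien-1-ol, via dilithio alkoxide 4 (not isolated)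
Conditions: 3, n-BuLi (2 equiv), TMEDA, Et2O, 0 °C → rt; then 2, THF, −78 → 0 °C
Reagents that add atoms: none
Why: C-alkylation of the 2-methylprop-2-en-1-ol dianion, whose allyl termini are equivalent, at the primary carbon of the allylic bromide (SN2) should form the C9–C10 bond and deliver C7–C9 with the exo-methylene and the C7 oxygen in place.

Step 3
Reactants: 5
Product: 6 tert-butyl{[(5E)-6,10-dimethyl-2-methylideneundeca-5,9-dien-1-yl]oxy}diphenylsilane
Conditions: TBDPSCl, imidazole, DMF, rt
Reagents that add atoms: tert-butyl(chloro)diphenylsilane CC(C)(C)[Si](Cl)(c1ccccc1)c1ccccc1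
Why: Silylation of the primary allylic alcohol gives an ether robust enough for the oxidation, Claisen and organolithium steps that follow.

Step 4
Reactants: 6
Product: 7 (2E,6E)-10-{[tert-butyl(diphenyl)silyl]oxymethyl}-2,6-dimethylundeca-2,6,10-trien-1-ol
Conditions: SeO2 (cat.), t-BuOOH, salicylic acid (cat.), CH2Cl2, 0 °C → rt
Reagents that add atoms: selenium dioxide O=[Se]=O (oxygen carrier); tert-butyl hydroperoxide CC(C)(C)OO (terminal oxidant)
Why: Catalytic SeO2 allylic oxidation (ene reaction then [2,3] shift) should take the (E)-methyl of the terminal trisubstituted olefin, the most accessible and electron-rich ene partner, and any enal 8 formed by over-oxidation is carried into step 5.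

Step 5
Reactants: 7
Product: 8 (2E,6E)-10-{[tert-butyl(diphenyl)silyl]oxymethyl}-2,6-dimethylundeca-2,6,10-trienal
Conditions: PhI(OAc)2, TEMPO (cat.), CH2Cl2, rt
Reagents that add atoms: none
Why: TEMPO/PhI(OAc)2 oxidation of a primary allylic alcohol should stop at the enal without E/Z isomerisation or attack on the other olefins.

Step 6
Reactants: 8
Product: 9 (4R,5E,9E)-13-{[tert-butyl(diphenyl)silyl]oxymethyl}-5,9-dimethyltetradeca-1,5,9,13-tetraen-4-ol
Conditions: (+)-Ipc2BOMe (from (−)-α-pinene), allylMgBr, Et2O, −78 °C → rt; then 8, −78 °C; NaOH, H2O2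
Reagents that add atoms: allylmagnesium bromide C=CC[Mg]Br
Why: Brown allylboration through a closed chair transition state; the (−)-α-pinene-derived allylborane adds to the Re face of the aldehyde (the sense that gives (R)-1-phenylbut-3-en-1-ol from benzaldehyde) and should set the C16 carbinol as (R).

Step 7
Reactants: 9
Product: 10 (5R,6E,10E)-14-{[tert-butyl(diphenyl)silyl]oxymethyl}-2,6,10-trimethylpentadeca-2,6,10,14-tetraen-5-ol
Conditions: Grubbs II (cat.), 2-methyl-2-butene (excess), CH2Cl2, rt → 40 °C
Reagents that add atoms: 2-methyl-2-butene CC=C(C)C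
Why: Olefin cross-metathesis of the monosubstituted terminal olefin with 2-methyl-2-butene should give the prenyl group, while the trisubstituted and 1,1-disubstituted olefins react far more slowly.

Step 8
Reactants: 10
Product: 12 ethyl (3R,6E)-10-{[tert-butyl(diphenyl)silyl]oxymethyl}-6-methyl-3-[(2E)-6-methylhepta-2,5-dien-2-yl]undeca-6,10-dienoate, via mixed ketene acetal 11 (not isolated)
Conditions: MeC(OEt)3, EtCO2H (cat.), xylene, 140 °C, EtOH distilled off
Reagents that add atoms: triethyl orthoacetate CCOC(C)(OCC)OCC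
Why: Johnson orthoester Claisen rearrangement through a chair transition state with the C17 chain pseudo-equatorial should give the (E)-C15=C16 olefin and transfer the (R) configuration of C16 suprafacially across the (E)-C15=C1 olefin to C1, which becomes (R).

Step 9
Reactants: 12
Product: 13 (3R,6E)-10-{[tert-butyl(diphenyl)silyl]oxymethyl}-6-methyl-3-[(2E)-6-methylhepta-2,5-dien-2-yl]undeca-6,10-dienal
Conditions: DIBAL-H (1.05 equiv), CH2Cl2, −78 °C; Rochelle salt
Reagents that add atoms: none
Why: Partial DIBAL reduction of the ester stops at the aldehyde because the tetrahedral aluminium hemiacetal is stable at −78 °C.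

Step 10
Reactants: 13
Product: 14 (5R,8E)-12-{[tert-butyl(diphenyl)silyl]oxymethyl}-2,8-dimethyl-5-[(2E)-6-methylhepta-2,5-dien-2-yl]trideca-1,8,12-trien-3-ol (C3 epimers)
Conditions: isopropenylMgBr, THF, −78 → 0 °C
Reagents that add atoms: isopropenylmagnesium bromide CC(=C)[Mg]Br
Why: Grignard 1,2-addition installs C4, its methyl and C5; the new C3 carbinol centre forms without control and is erased in step 12.

Step 11
Reactants: 14
Product: 15 tributyl[({(5R,8E)-12-{[tert-butyl(diphenyl)silyl]oxymethyl}-2,8-dimethyl-5-[(2E)-6-methylhepta-2,5-dien-2-yl]trideca-1,8,12-trien-3-yl}oxy)methyl]stannane (C3 epimers)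
Conditions: KH, THF, 0 °C; Bu3SnCH2I, rt
Reagents that add atoms: tributyl(iodomethyl)stannane CCCC[Sn](CCCC)(CCCC)CI
Why: Williamson O-alkylation of the potassium alkoxide with the iodomethylstannane should give the stannylmethyl ether needed for the Still–Wittig rearrangement.

Step 12
Reactants: 15
Product: 17 (3Z,6R,9E)-13-{[tert-butyl(diphenyl)silyl]oxymethyl}-3,9-dimethyl-6-[(2E)-6-methylhepta-2,5-dien-2-yl]tetradeca-3,9,13-trien-1-ol, via α-alkoxymethyllithium 16 (not isolated)
Conditions: n-BuLi, THF, −78 °C
Reagents that add atoms: none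
Why: Still–Wittig [2,3] rearrangement: tin–lithium exchange gives the α-alkoxymethyllithium, which rearranges through an envelope transition state with the C2 chain pseudo-axial (avoiding the C4 methyl), so both C3 epimers should converge on the (Z)-C3=C4 homoallylic alcohol with C6 as CH2OH.

Step 13
Reactants: 17
Product: 18 tert-butyl{[(5E,9R,11Z)-14-iodo-6,12-dimethyl-2-methylidene-9-[(2E)-6-methylhepta-2,5-dien-2-yl]tetradeca-5,11-dien-1-yl]oxy}diphenylsilane
Conditions: I2, PPh3, imidazole, CH2Cl2, 0 °C → rt
Reagents that add atoms: iodine II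
Why: Appel-type iodination of the primary alcohol via the alkoxyphosphonium salt (SN2) should not touch the olefins or the silyl ether.

Step 14
Reactants: 18
Product: 19 (5E,9R,11Z)-14-iodo-6,12-dimethyl-2-methylidene-9-[(2E)-6-methylhepta-2,5-dien-2-yl]tetradeca-5,11-dien-1-ol
Conditions: HF·pyridine, pyridine, THF, 0 °C → rt
Reagents that add atoms: none
Why: Buffered HF·pyridine desilylation is non-basic, so the homoallylic iodide should be spared from E2 elimination or fluoride displacement.

Step 15
Reactants: 20 thiophenol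
Product: 21 benzenesulfenyl chloride
Conditions: NCS, CH2Cl2, 0 °C → rt; taken up in pentane, filtered, used as a THF solution
Reagents that add atoms: N-chlorosuccinimide O=C1CCC(=O)N1Cl
Why: S-chlorination of the thiol with one equivalent of NCS gives the sulfenyl chloride.

Step 16
Reactants: 19; 21 benzenesulfenyl chloride
Product: 23 {[(5E,9R,11Z)-14-iodo-6,12-dimethyl-2-methylidene-9-[(2E)-6-methylhepta-2,5-dien-2-yl]tetradeca-5,11-dien-1-yl]sulfinyl}benzene (mixture at sulfur), via allyl sulfenate 22 (not isolated)
Conditions: LiHMDS (1.0 equiv), THF, −78 °C; then 21, −78 °C → rt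
Reagents that add atoms: none
Why: O-sulfenylation of the pre-formed alkoxide at −78 °C should outpace addition of the sulfenyl chloride to the olefins, and the allyl sulfenate then undergoes the [2,3] sulfenate → sulfoxide rearrangement to the thermodynamically preferred allyl sulfoxide, placing sulfur on C7 and the exo-methylene on C8 (sulfur centre uncontrolled and irrelevant).

Step 17
Reactants: 23
Product: 25 (1R,3Z,11E)-4,12-dimethyl-8-methylidene-1-[(2E)-6-methylhepta-2,5-dien-2-yl]-7-(phenylsulfinyl)cyclotetradeca-3,11-diene (mixture at C7 and sulfur), via lithiated sulfoxide 24 (not isolated)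
Conditions: LDA (1.1 equiv), THF (0.002 M), −78 → −20 °C
Reagents that add atoms: none
Why: Proposed new method: LDA removes the C7 proton, which is both α to the sulfinyl group and allylic, and the lithium-bridged allyl anion 24 displaces the primary C6 iodide by intramolecular SN2, forming the C6–C7 bond. The closest known reactions are the intermolecular α-alkylation of lithiated allyl aryl sulfoxides with primary iodides and the macrocyclisation of sulfide- or sulfone-stabilised allyl anions to 14-membered terpenoid rings; joining the two in a sulfoxide-anion macrocyclisation is the new element. The 14-membered carbocycle closes in the 14-exo-tet mode, helped by three trisubstituted olefins that cut down the rotatable bonds of the chain. The new C7 stereocentre is not controlled by any element of the substrate and need not be, since every C7/sulfur epimer passes through the same [2,3] shift in step 18, while C1 is remote and untouched. The step needs α- over γ-alkylation (γ would give a 16-membered vinyl sulfoxide), which the lithium counter-ion in THF without HMPA should secure by bridging the sulfinyl oxygen and C7, together with the soft iodide leaving group. It also needs substitution to win over E2 at the homoallylic iodide and over oligomerisation, which the weakly basic stabilised carbanion, low temperature and high dilution should secure.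

Step 18
Reactants: 25
Product: 27 [(1R,3Z,7E,11E)-4,12-dimethyl-1-[(2E)-6-methylhepta-2,5-dien-2-yl]cyclotetradeca-3,7,11-trien-8-yl]methanol (target locants), via macrocyclic sulfenate 26 (not isolated)
Conditions: P(OMe)3, MeOH, rt → 50 °C
Reagents that add atoms: none
Why: Mislow–Evans rearrangement: the reversible [2,3] sulfoxide → sulfenate shift moves the double bond to C7=C8 and oxygen to the former exo-methylene carbon, the thiophile cleaves the S–O bond, and the pseudo-equatorial preference of C6 in the five-membered transition state should place C6 trans to CH2OH (7E), a ring-cis olefin that the 14-membered ring accommodates.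

**Compound list**

1 | geraniol | CC(C)=CCC/C(C)=C/CO | starting material
2 | geranyl bromide | CC(C)=CCC/C(C)=C/CBr | intermediate
3 | 2-methylprop-2-en-1-ol | C=C(C)CO | starting material
4 | dilithio alkoxide of 3 (lithium 2-(lithiomethyl)prop-2-en-1-olate) | [Li]CC(=C)CO[Li] | intermediate (not isolated)
5 | (5E)-6,10-dimethyl-2-methylideneundeca-5,9-dien-1-ol | CC(C)=CCC/C(C)=C/CCC(=C)CO | intermediate
6 | TBDPS ether of 5 | CC(C)=CCC/C(C)=C/CCC(=C)CO[Si](c1ccccc1)(c1ccccc1)C(C)(C)C | intermediate
7 | (2E,6E)-C16 allylic alcohol | OC/C(C)=C/CC/C(C)=C/CCC(=C)CO[Si](c1ccccc1)(c1ccccc1)C(C)(C)C | intermediate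
8 | (2E,6E)-C16 enal | O=C/C(C)=C/CC/C(C)=C/CCC(=C)CO[Si](c1ccccc1)(c1ccccc1)C(C)(C)C | intermediate
9 | (R)-C16 allyl carbinol | C=CC[C@@H](O)/C(C)=C/CC/C(C)=C/CCC(=C)CO[Si](c1ccccc1)(c1ccccc1)C(C)(C)C | intermediate
10 | (R)-C16 prenyl carbinol | CC(C)=CC[C@@H](O)/C(C)=C/CC/C(C)=C/CCC(=C)CO[Si](c1ccccc1)(c1ccccc1)C(C)(C)C | intermediate
11 | 1-ethoxyvinyl ether of 10 (mixed ketene acetal on C16–O) | C=C(OCC)O[C@H](CC=C(C)C)/C(C)=C/CC/C(C)=C/CCC(=C)CO[Si](c1ccccc1)(c1ccccc1)C(C)(C)C | intermediate (not isolated)
12 | (1R) ethyl ester (C3 = CO2Et) | CCOC(=O)C[C@@H](CC/C(C)=C/CCC(=C)CO[Si](c1ccccc1)(c1ccccc1)C(C)(C)C)/C(C)=C/CC=C(C)C | intermediate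
13 | (1R) C3 aldehyde | O=CC[C@@H](CC/C(C)=C/CCC(=C)CO[Si](c1ccccc1)(c1ccccc1)C(C)(C)C)/C(C)=C/CC=C(C)C | intermediate
14 | (1R) C3 isopropenyl carbinol, C3 epimers | C=C(C)C(O)C[C@@H](CC/C(C)=C/CCC(=C)CO[Si](c1ccccc1)(c1ccccc1)C(C)(C)C)/C(C)=C/CC=C(C)C | intermediate
15 | tributylstannylmethyl ether of 14 | CCCC[Sn](CCCC)(CCCC)COC(C(C)=C)C[C@@H](CC/C(C)=C/CCC(=C)CO[Si](c1ccccc1)(c1ccccc1)C(C)(C)C)/C(C)=C/CC=C(C)C | intermediate
16 | lithiomethyl ether of 14 (C3–O–CH2Li) | [Li]COC(C(C)=C)C[C@@H](CC/C(C)=C/CCC(=C)CO[Si](c1ccccc1)(c1ccccc1)C(C)(C)C)/C(C)=C/CC=C(C)C | intermediate (not isolated)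
17 | (1R,3Z) C6 alcohol, C7–OTBDPS | OCC/C(C)=C\C[C@@H](CC/C(C)=C/CCC(=C)CO[Si](c1ccccc1)(c1ccccc1)C(C)(C)C)/C(C)=C/CC=C(C)C | intermediate
18 | (1R,3Z) C6 iodide, C7–OTBDPS | ICC/C(C)=C\C[C@@H](CC/C(C)=C/CCC(=C)CO[Si](c1ccccc1)(c1ccccc1)C(C)(C)C)/C(C)=C/CC=C(C)C | intermediate
19 | (1R,3Z) C6 iodide, C7 allylic alcohol | ICC/C(C)=C\C[C@@H](CC/C(C)=C/CCC(=C)CO)/C(C)=C/CC=C(C)C | intermediate
20 | thiophenol | Sc1ccccc1 | starting material
21 | benzenesulfenyl chloride | ClSc1ccccc1 | intermediate
22 | benzenesulfenate ester of 19 | ICC/C(C)=C\C[C@@H](CC/C(C)=C/CCC(=C)COSc1ccccc1)/C(C)=C/CC=C(C)C | intermediate (not isolated)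
23 | seco precursor: C6 iodide, C7 phenylsulfinyl, C8 exo-methylene (mixture at S) | ICC/C(C)=C\C[C@@H](CC/C(C)=C/CCC(=C)CS(=O)c1ccccc1)/C(C)=C/CC=C(C)C | intermediate
24 | C7-lithio derivative of 23 | ICC/C(C)=C\C[C@@H](CC/C(C)=C/CCC(=C)C([Li])S(=O)c1ccccc1)/C(C)=C/CC=C(C)C | intermediate (not isolated)
25 | 14-membered ring, C7 phenylsulfinyl, C8 exo-methylene (mixture at C7 and S) | CC(C)=CC/C=C(\C)[C@H]1C/C=C(/C)CCC(S(=O)c2ccccc2)C(=C)CC/C=C(\C)CC1 | intermediate
26 | macrocyclic benzenesulfenate of 27 | CC(C)=CC/C=C(\C)[C@H]1C/C=C(/C)CC/C=C(/COSc2ccccc2)CC/C=C(\C)CC1 | intermediate (not isolated)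
27 | CNP0355114.1 | CC(C)=CC/C=C(\C)[C@H]1C/C=C(/C)CC/C=C(/CO)CC/C=C(\C)CC1 | target

**Totals**

Total step count: 18. Longest linear sequence: 17 (steps 1–14 and 16–18; step 15 is a one-step side branch).

**Steps most likely to fail**

1. Step 17 (proposed new method). The carbanion may alkylate through its γ terminus to a 16-membered vinyl sulfoxide, eliminate the homoallylic iodide, or react intermolecularly. The fallback uses known chemistry: sulfur is carried at the sulfide level and the ring is closed with a sulfide-stabilised allyllithium. It sets out from alcohol 17 and returns at 25.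
   - 17 is converted (PPh3, NCS, CH2Cl2) into the C6 chloride F1.
   - F1 is desilylated (HF·pyridine) to the chloro allylic alcohol F2.
   - F2 is thioetherified (PhSSPh, Bu3P, pyridine) to the chloro allyl phenyl sulfide F3.
   - n-BuLi/DABCO in THF at −78 °C → rt under high dilution should close the ring to the macrocyclic allyl phenyl sulfide F4; a primary chloride tolerates the alkyllithium.
   - mCPBA (1 equiv, CH2Cl2, −78 °C) should oxidise F4 to 25, where the route is rejoined.

2. Step 18. Ring strain may force C6 pseudo-axial in the [2,3] transition state and erode the geometric control, giving the C7=C8 isomer with C6 cis to CH2OH. The fallback sets out from 25 and returns at 27.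
   - The rearrangement is run as in step 18 and the crude alcohol mixture is oxidised (MnO2, CH2Cl2) to the macrocyclic enal isomer mixture F5.
   - F5 is equilibrated by reversible conjugate addition of a nucleophilic catalyst (PhSH/Et3N, cat.) to the thermodynamically preferred (7E)-enal F6, with CHO trans to C6. Radical or iodine conditions are avoided so that the (Z)-C3=C4 olefin is not scrambled.
   - Luche reduction (NaBH4, CeCl3, MeOH, 0 °C) of F6 should give 27.

3. Step 4. The selenium oxidant may attack the internal C11=C12 olefin or over-oxidise, because 6 carries two trisubstituted olefins without a deactivating group. The fallback builds the enal from the terminal olefin by cleavage and re-olefination. It sets out from 6 and returns at 8, bypassing 7.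
   - Terminal-selective bromohydrin formation (NBS, THF–H2O, 0 °C) gives the bromohydrin F7.
   - K2CO3/MeOH closes F7 to the terminal epoxide F8.
   - H5IO6 (THF–Et2O) cleaves F8 to the trisnor aldehyde F9.
   - Wittig reaction of F9 with 2-(triphenylphosphoranylidene)propanal (toluene, 80 °C) should give the (E)-enal 8.

**Further compounds**

F1 | step 17 | (1R,3Z) C6 chloride, C7–OTBDPS | ClCC/C(C)=C\C[C@@H](CC/C(C)=C/CCC(=C)CO[Si](c1ccccc1)(c1ccccc1)C(C)(C)C)/C(C)=C/CC=C(C)C
F2 | step 17 | (1R,3Z) C6 chloride, C7 allylic alcohol | ClCC/C(C)=C\C[C@@H](CC/C(C)=C/CCC(=C)CO)/C(C)=C/CC=C(C)C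
F3 | step 17 | (1R,3Z) C6 chloride, C7 phenylthio, C8 exo-methylene | ClCC/C(C)=C\C[C@@H](CC/C(C)=C/CCC(=C)CSc1ccccc1)/C(C)=C/CC=C(C)C
F4 | step 17 | 14-membered ring, C7 phenylthio, C8 exo-methylene (mixture at C7) | CC(C)=CC/C=C(\C)[C@H]1C/C=C(/C)CCC(Sc2ccccc2)C(=C)CC/C=C(\C)CC1
F5 | step 18 | macrocyclic C8 enal, C7=C8 isomer mixture | CC(C)=CC/C=C(\C)[C@H]1C/C=C(/C)CCC=C(C=O)CC/C=C(\C)CC1
F6 | step 18 | macrocyclic (7E)-C8 enal | CC(C)=CC/C=C(\C)[C@H]1C/C=C(/C)CC/C=C(/C=O)CC/C=C(\C)CC1
F7 | step 4 | terminal bromohydrin of 6 (racemic) | CC(C)(O)C(Br)CC/C(C)=C/CCC(=C)CO[Si](c1ccccc1)(c1ccccc1)C(C)(C)C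
F8 | step 4 | terminal epoxide of 6 (racemic) | CC1(C)OC1CC/C(C)=C/CCC(=C)CO[Si](c1ccccc1)(c1ccccc1)C(C)(C)C
F9 | step 4 | trisnor aldehyde (C1 = CHO) | O=CCC/C(C)=C/CCC(=C)CO[Si](c1ccccc1)(c1ccccc1)C(C)(C)C
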